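## Structural features

The target consists of two trans-2,3-diaryl-2,3-dihydrobenzofurans. Arene ring A is fused to dihydrofuran ring B (O1, C2, C3, C3a, C7a) and arene ring C to dihydrofuran ring D (O1', C2', C3', C3a', C7a'); the C2–C7' bond joins them, so ring C is both the benzo ring of the lower unit and the C2 aryl group of the upper one. Ring A bears a hydroxyl group at C4 and an (E)-4-hydroxystyryl arm at C6; C3 and C3' each carry a 3,5-dihydroxyphenyl ring, C2' a 2,4-dihydroxyphenyl ring, and C4', next to C3a', a hydroxyl group. The four stereocentres form two adjacent pairs, C2/C3 and C2'/C3', each trans and all R; flat ring C lies between the pairs, so neither can direct the other and absolute control is needed twice. The benzylic ether bonds C2–O1 and C2'–O1' sit beside arenes with ortho and para oxygens and ionise easily under acid, and the nine phenols and the stilbene double bond are sensitive to oxidants, electrophiles and light. The real difficulty is to make the aryl–C(sp3) bonds C3–C3a and C3'–C3a' beside an oxygenated benzylic carbon, trans and in one absolute sense, and to place on C3 and C3' rings with a 3,5-dioxygenation pattern that electrophilic arylation cannot deliver. The key step uses the fact that ring D, with the C4' oxygen beside C3a' and the dioxygenated aryl group on C2', is a ring-contracted 5-oxygenated flavanone: O1', C2', C3' and C3a' correspond to O1, C2, C3 and C4a of a chroman-4-one whose carbonyl carbon C4 has been moved out of the ring onto C3', where it later serves as the departing carboxyl group; rings B and A stand in the same relationship.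

## Logic of the disconnections

33 to 32 to 31. Seven O–CH3 bonds and then two O–SO2CH3 bonds are cut. All phenols stay masked to the end. Seven are methyl ethers. The two on the aryl group at C2' are methanesulfonates, because methyl ethers there would make that ring the better migrating group in the key step and a target for the oxidant. The demand is that deprotection must not ionise C2–O1 or C2'–O1' or add to the alkene, so the sulfonates go first under base and the Lewis acid comes last.

31 to 29 and 30. The C6–vinyl bond is cut. The stilbene then never meets the iodine oxidant or the nickel catalyst. The demand is an E-selective Heck reaction on an aryl chloride that has survived every earlier step.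

29 to 25 and 28, then 25 to 24 to 23. Both the C3–aryl and the C3'–aryl bonds are cut together. The carboxyl carbons expelled by the two ring contractions are radical precursors, and one reagent delivers both 3,5-dimethoxyphenyl rings after the last oxidation. These very electron-rich rings therefore never see trivalent iodine. The demand is two trans-selective radical captures, with the aryl chloride and the sulfonates inert to nickel.

23 to 20. The C3–C3a bond of ring B is cut and C4–C4a of a chromanone restored (second ring contraction). This turns ring B into a flavanone that can be assembled by conjugate addition. The demand is that the ring A carbon migrates, not ring C.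

20 to 13 and 19. The C2–C7' bond is cut. This divides the molecule into two halves of similar size and lets a catalyst set C2. The demand is transfer of a hindered, ortho-alkoxy aryl group under catalyst control.

13 to 12. The C7'–B bond is exchanged for C7'–Br; the bromide is inert until it is needed.

12 to 9 (key disconnection). The C3'–C3a' bond is cut and C4–C4a of the flavanone restored. Ring D becomes a six-membered ketone with a single stereocentre. The demand is migration of the ring C carbon only, with retention at C2'.

9 to 8 and 3. The C2'–aryl bond is cut. Both partners become achiral and the stereocentre comes from a ligand. The demand is face-selective addition that leaves the C–Br bond alone.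

8 to 6 to 4. The pyranone C2 carbon and then the acetyl group are removed, back to a phenol whose bromine is already ortho to the hydroxyl group. This avoids having to brominate a hydroxyacetophenone with uncertain site selectivity. The demand is acylation at the one free ortho position.

3 to 2 to 1; 19 to 17 to 16 to 14; 28 to 26. These cut C–B and O–S bonds, the pyranone carbon, one O–CH3 bond, the aryl–acetyl bond, and the C–Zn bond. Each ends at a catalogue arene whose substitution pattern is already fixed.

## Other disconnections considered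

Alternative 1: The cut is the O1–C2 bond of ring B.
- Forward step: the N-acyloxyphthalimide A2, under Ir(ppy)3 and visible light, would decarboxylate to a C2 benzylic radical. Oxidation to the cation and capture by the ring A silyl ether oxygen would give A1.
- In favour: the cation is stabilised by the ortho and para oxygens of ring C. The electron richness of ring C, a liability in step 12 of the chosen plan, is an asset here, and no aryl shift can compete. On this point the alternative is better. The aryl bromide survives photoredox conditions, which is equal to carrying a chloride through nickel.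
- Against: A2 needs its C3 stereocentre set beforehand by a separate enantioselective construction of a 3,4-diaryl dihydrocoumarin. Three operations (lactone opening, silylation, active ester) precede the key step. The trans relationship relies on closure anti to the C3 aryl group, and loss of a proton to a stilbene could compete.
- Comparison: structurally it addresses ring B only, and ring D would still be made as in steps 3 to 6. Mechanistically it is a cation capture, against a stereospecific shift in the chosen plan. Step economy is about equal.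

Alternative 2: The cuts are C3a–C7a and C6–C7 of ring A.
- Forward step: heating the alkynyl ether A4 would give an intramolecular cycloaddition across C3 and C6 of its pyrone. Decarboxylation of the bridged lactone would then give A3, with ring A aromatic and ring B closed.
- In favour: this is the most convergent plan. The styryl arm is already present, so no halogen handle and no Heck step are needed. No oxidant is used, and the stereocentres are not touched. After the key step only deprotection remains, which is better than the chosen plan.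
- Against: the two acyclic stereocentres of A4 must be set anti and in absolute terms and attached to C3 of a 4-methoxypyrone. A terminal alkynyl ether of a hindered secondary benzylic alcohol is prone to sigmatropic rearrangement and ketene formation at the temperatures the cycloaddition needs. The styryl diene could also take part.
- Comparison: structurally it builds rings A and B at once, where the chosen plan contracts a preformed ring. Mechanistically it is pericyclic and equal or better at preserving stereocentres. It is shorter after the key step but longer and less certain before it.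

Alternative 3: The cuts are C3–C3a and O1–C2 of ring B.
- Forward step: Mn(OAc)3 (trivalent manganese) would oxidise the dione A6 to its C2 radical. Addition to the stilbene A7 at the carbon bearing the 3,5-dimethoxyphenyl ring, oxidation, and closure by the enol oxygen would give A5.
- In favour: two bonds form in one step from a stilbene made by olefination. Regiochemistry is guided by the cation-stabilising power of ring C, and the trans 2,3-diaryl arrangement is the stable one. The reaction class is as well established as the chosen ring contraction, so it is equal on precedent.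
- Against: nothing controls the face of the stilbene. The ring D stereocentres are too remote, so both trans diastereomers are to be expected. Ring A must then be aromatised and O-methylated, and the ester turned into the styryl arm by reduction, oxidation and olefination.
- Comparison: structurally it is convergent. Mechanistically it is a radical–polar annulation without absolute control, which is worse than the ligand-controlled chosen plan. It is longer after the key step.

Key step: step 6

Remarks on the chemistry (assumptions and design choices):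
- Benzofuran numbering is used for rings B/A (unprimed) and D/C (primed). Chromanone numbering (O1, C2, C3, C4, C4a … C8a) is used for the flavanones.
- Flavanone 9 and ester 12 map atom for atom onto ring D. C2 of 9 is R as required at C2', and 12 is the (2R,3R) trans ester. No change of skeleton or configuration is needed, only of protecting and spectator groups.
- Assumption: (S)-t-BuPyOx is taken to give the R flavanone, by analogy with its facial sense on cyclic enones. If the sense is opposite, the R ligand is used with no other change.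
- Compounds 1, 4, 14, 26 and 30 are catalogue chemicals.

## Route

Step 1
Reactants: 1 4-bromobenzene-1,3-diol
Product: 2 4-bromo-1,3-phenylene dimethanesulfonate
Conditions: MsCl (2.3 equiv), Et3N, CH2Cl2, 0 °C to rt
Reagents that add atoms: methanesulfonyl chloride, CS(=O)(=O)Cl
Why: Double O-sulfonylation of the phenols; the sulfonates turn the future C2' aryl ring into an electron-poor, poorly migrating group that the iodine oxidant will not attack.

Step 2
Reactants: 2 4-bromo-1,3-phenylene dimethanesulfonate
Product: 3 [2,4-bis(methylsulfonyloxy)phenyl]boronic acid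
Conditions: B2(OH)4 (1.5 equiv), Pd(OAc)2 (2 mol%), XPhos (4 mol%), KOAc, EtOH, 80 °C
Reagents that add atoms: tetrahydroxydiboron, OB(O)B(O)O
Why: Miyaura-type borylation with tetrahydroxydiboron gives the boronic acid directly; oxidative addition into C–Br is far faster than into aryl methanesulfonates, and acetate is too weak a base to cleave them.

Step 3
Reactants: 4 2-bromo-5-methoxyphenol
Product: 6 1-(3-bromo-2-hydroxy-6-methoxyphenyl)ethan-1-one, via ketimine 5 (not isolated)
Conditions: BCl3 (1.1 equiv), MeCN, AlCl3 (1 equiv), CH2Cl2, 0 °C to rt; then 2 M HCl, 80 °C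
Reagents that add atoms: acetonitrile, CC#N; water, O
Why: Sugasawa-type ortho-acylation: the aryloxydichloroborane delivers the nitrile only to the free ortho position between the hydroxyl and methoxy groups, and hydrolysis of ketimine 5 gives the ketone. The bromine thus ends up beside the hydroxyl group without any regiochemical ambiguity.

Step 4
Reactants: 6 1-(3-bromo-2-hydroxy-6-methoxyphenyl)ethan-1-one
Product: 8 8-bromo-5-methoxy-4H-chromen-4-one, via enaminone 7 (not isolated)
Conditions: Me2NCH(OMe)2, toluene, 100 °C; then conc. HCl, CH2Cl2, 40 °C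
Reagents that add atoms: N,N-dimethylformamide dimethyl acetal, COC(OC)N(C)C
Why: Enaminone chromone synthesis: condensation at the acetyl methyl group, then acid-promoted addition of the phenol and loss of dimethylamine.

Step 5
Reactants: 8 8-bromo-5-methoxy-4H-chromen-4-one; 3 [2,4-bis(methylsulfonyloxy)phenyl]boronic acid (2 equiv)
Product: 9 (2R)-8-bromo-2-[2,4-bis(methylsulfonyloxy)phenyl]-5-methoxy-2,3-dihydro-4H-chromen-4-one
Conditions: Pd(O2CCF3)2 (5 mol%), (S)-4-tert-butyl-2-(pyridin-2-yl)-4,5-dihydrooxazole [(S)-t-BuPyOx] (6 mol%), NH4PF6 (30 mol%), H2O (5 equiv), ClCH2CH2Cl, 60 °C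
Reagents that add atoms: none
Why: Asymmetric conjugate addition of an arylboronic acid to a chromone with a cationic divalent palladium/pyridine-oxazoline catalyst; the ligand selects the face of C2 and so sets the R centre. The metal stays divalent, so the C–Br bond is spared, and the electron-poor boronic acid resists protodeboronation.

Step 6
Reactants: 9 (2R)-8-bromo-2-[2,4-bis(methylsulfonyloxy)phenyl]-5-methoxy-2,3-dihydro-4H-chromen-4-one
Product: 12 methyl (2R,3R)-7-bromo-2-[2,4-bis(methylsulfonyloxy)phenyl]-4-methoxy-2,3-dihydro-1-benzofuran-3-carboxylate, via enol ether 10 (not isolated), via iodane ketal 11 (not isolated)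
Conditions: PhI(OAc)2 (1.2 equiv), conc. H2SO4 (2 equiv), HC(OMe)3, 0 °C to rt; aq. NaHCO3
Reagents that add atoms: trimethyl orthoformate, COC(OC)OC
Why: Acid and the orthoformate should convert ketone 9 into enol ether 10; electrophilic trivalent iodine then attacks C3 of 10 on the face away from the C2 aryl group and methanol caps the C4 oxocarbenium ion, giving 11 with aryl group and iodane both equatorial. In that half-chair the C4–C4a bond is antiperiplanar to the C3–I bond, so arene carbon C4a moves from C4 to C3 as iodobenzene leaves, and the dimethoxycarbenium ion left at C4 is quenched to the methyl ester on work-up. The closest known reaction type is the oxidative ring contraction of flavanones by PhI(OAc)2 or Tl(NO3)3 in trimethyl orthoformate to methyl trans-2-aryl-2,3-dihydrobenzofuran-3-carboxylates. Ring D is closed by contraction of the existing oxygen heterocycle: the new C3'–C3a' bond comes from a 1,2-shift, no C–O bond is made or broken, and C2' therefore keeps its configuration. The new centre C3' is controlled by C2': the iodane enters trans, the shift inverts C3, and the ester emerges trans to the aryl group, which is also the more stable arrangement. The selectivity needed is migration of C4a and not of the C2 aryl group (which would lead to an isoflavone). It is secured by the antiperiplanar geometry of the diequatorial iodane, by the two ortho oxygens (O1 and the C5 methoxy group) that stabilise the bridged transition state of the ring C carbon, and by the two methanesulfonyloxy groups, which make the C2 aryl ring a poor migrating group and too electron-poor for the oxidant or for acid ionisation at C2.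

Step 7
Reactants: 12 methyl (2R,3R)-7-bromo-2-[2,4-bis(methylsulfonyloxy)phenyl]-4-methoxy-2,3-dihydro-1-benzofuran-3-carboxylate
Product: 13 [(2R,3R)-2-[2,4-bis(methylsulfonyloxy)phenyl]-4-methoxy-3-(methoxycarbonyl)-2,3-dihydro-1-benzofuran-7-yl]boronic acid
Conditions: B2(OH)4 (2 equiv), Pd(OAc)2 (3 mol%), XPhos (6 mol%), KOAc, EtOH, 80 °C
Reagents that add atoms: tetrahydroxydiboron, OB(O)B(O)O
Why: Miyaura-type borylation of the aryl bromide; the sulfonates and the ester are inert to this catalyst, and acetate is too weak a base to enolise the C3 ester.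

Step 8
Reactants: 14 1-chloro-3,5-dimethoxybenzene
Product: 16 1-(4-chloro-2,6-dimethoxyphenyl)ethan-1-one, via aryllithium 15 (not isolated)
Conditions: n-BuLi, THF, 0 °C; then MeC(O)N(OMe)Me, −78 °C to rt; aq. NH4Cl
Reagents that add atoms: N-methoxy-N-methylacetamide, CC(=O)N(C)OC
Why: Directed ortho-lithiation at the position flanked by both methoxy groups (the chloride does not exchange), then acylation by the N-methoxy-N-methylamide, whose chelated adduct prevents over-addition.

Step 9
Reactants: 16 1-(4-chloro-2,6-dimethoxyphenyl)ethan-1-one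
Product: 17 1-(4-chloro-2-hydroxy-6-methoxyphenyl)ethan-1-one
Conditions: BCl3 (1.1 equiv), CH2Cl2, −78 to 0 °C; aq. work-up
Reagents that add atoms: none
Why: Chelation-controlled cleavage of a methyl ether ortho to the ketone; the boron chelate formed stops the reaction after one of the two equivalent ethers.

Step 10
Reactants: 17 1-(4-chloro-2-hydroxy-6-methoxyphenyl)ethan-1-one
Product: 19 7-chloro-5-methoxy-4H-chromen-4-one, via enaminone 18 (not isolated)
Conditions: Me2NCH(OMe)2, toluene, 100 °C; then conc. HCl, CH2Cl2, 40 °C
Reagents that add atoms: N,N-dimethylformamide dimethyl acetal, COC(OC)N(C)C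
Why: Enaminone chromone synthesis as in step 4; the chlorine ends up para to the future migrating carbon and meta to both ring oxygens.

Step 11
Reactants: 13 ring C/D boronic acid; 19 7-chloro-5-methoxy-4H-chromen-4-one (2 equiv)
Product: 20 methyl (2R,3R)-2-[2,4-bis(methylsulfonyloxy)phenyl]-7-[(2R)-7-chloro-5-methoxy-4-oxo-3,4-dihydro-2H-chromen-2-yl]-4-methoxy-2,3-dihydro-1-benzofuran-3-carboxylate
Conditions: Pd(O2CCF3)2 (10 mol%), (S)-t-BuPyOx (12 mol%), NH4PF6 (30 mol%), H2O (5 equiv), ClCH2CH2Cl, 60 °C
Reagents that add atoms: none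
Why: The same palladium/pyridine-oxazoline conjugate addition joins the two halves and forms C2–C7'; the ligand, not the distant centres of ring D, should fix the new C2 centre as R. The cheap chromone is used in excess, and the aryl chloride, ester and sulfonates are inert to divalent palladium.

Step 12
Reactants: 20 flavanone carrying the ring C/D unit at C2
Product: 23 methyl (2R,3R)-2-[(2R,3R)-2-[2,4-bis(methylsulfonyloxy)phenyl]-4-methoxy-3-(methoxycarbonyl)-2,3-dihydro-1-benzofuran-7-yl]-6-chloro-4-methoxy-2,3-dihydro-1-benzofuran-3-carboxylate, via enol ether 21 (not isolated), via iodane ketal 22 (not isolated)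
Conditions: PhI(OAc)2 (1.2 equiv), conc. H2SO4 (2 equiv), HC(OMe)3, 0 °C to rt; aq. NaHCO3
Reagents that add atoms: trimethyl orthoformate, COC(OC)OC
Why: Second oxidative ring contraction of a flavanone, as in step 6: in 22 the ring A carbon C4a, flanked by O1 and the C5 methoxy group, shifts from C4 to C3 anti to the departing iodobenzene and gives the trans ester of ring B. The sulfonated ring and the ester of ring D are inert, and the 3,5-dimethoxyphenyl rings are not yet present, so the oxidant has no electron-rich bystander.

Step 13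
Reactants: 23 diester
Product: 24 (2R,3R)-2-[(2R,3R)-2-[2,4-bis(methylsulfonyloxy)phenyl]-3-carboxy-4-methoxy-2,3-dihydro-1-benzofuran-7-yl]-6-chloro-4-methoxy-2,3-dihydro-1-benzofuran-3-carboxylic acid
Conditions: Me3SnOH (8 equiv), ClCH2CH2Cl, 80 °C; then 1 M HCl
Reagents that add atoms: trimethyltin hydroxide, C[Sn](C)(C)O
Why: Neutral hydrolysis of both methyl esters with trimethyltin hydroxide. Alkali hydroxide is avoided because enolisation at C3 or C3' could open the dihydrofurans by β-elimination of the phenoxide, and the sulfonates are spared.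

Step 14
Reactants: 24 diacid
Product: 25 1,3-dioxoisoindolin-2-yl (2R,3R)-2-[(2R,3R)-2-[2,4-bis(methylsulfonyloxy)phenyl]-3-[(1,3-dioxoisoindolin-2-yl)oxycarbonyl]-4-methoxy-2,3-dihydro-1-benzofuran-7-yl]-6-chloro-4-methoxy-2,3-dihydro-1-benzofuran-3-carboxylate
Conditions: N-hydroxyphthalimide (2.4 equiv), i-PrN=C=N-i-Pr (2.4 equiv), DMAP (cat.), CH2Cl2, rt
Reagents that add atoms: N-hydroxyphthalimide, O=C1c2ccccc2C(=O)N1O
Why: Carbodiimide esterification of both acids to the redox-active N-acyloxyphthalimides.

Step 15
Reactants: 26 1-bromo-3,5-dimethoxybenzene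
Product: 28 (3,5-dimethoxyphenyl)zinc chloride, via Grignard reagent 27 (not isolated)
Conditions: Mg, LiCl, THF, rt; then ZnCl2, THF, 0 °C to rt; solution used directly
Reagents that add atoms: zinc chloride, Cl[Zn]Cl
Why: Grignard formation followed by transmetalation to zinc gives an arylzinc mild enough to tolerate esters, sulfonates and the aryl chloride.

Step 16
Reactants: 25 bis(N-acyloxyphthalimide); 28 (3,5-dimethoxyphenyl)zinc chloride (6 equiv)
Product: 29 (2R,3R)-2-[(2R,3R)-2-[2,4-bis(methylsulfonyloxy)phenyl]-3-(3,5-dimethoxyphenyl)-4-methoxy-2,3-dihydro-1-benzofuran-7-yl]-6-chloro-3-(3,5-dimethoxyphenyl)-4-methoxy-2,3-dihydro-1-benzofuran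
Conditions: NiCl2(glyme) (40 mol%), 4,4'-di-tert-butyl-2,2'-bipyridine (80 mol%), THF/DMF, rt
Reagents that add atoms: none
Why: Nickel-catalysed decarboxylative Negishi-type arylation of redox-active esters: electron transfer to each ester releases CO2 and a benzylic radical at C3 or C3', which aryl–nickel captures and couples. The aryl group should enter anti to the neighbouring C2 substituent and give both trans pairs. The unactivated aryl chloride and the sulfonates should not react with bipyridine-ligated nickel at rt.

Step 17
Reactants: 29 bis-arylated aryl chloride; 30 4-methoxystyrene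
Product: 31 (2R,3R)-2-[(2R,3R)-2-[2,4-bis(methylsulfonyloxy)phenyl]-3-(3,5-dimethoxyphenyl)-4-methoxy-2,3-dihydro-1-benzofuran-7-yl]-3-(3,5-dimethoxyphenyl)-4-methoxy-6-[(E)-2-(4-methoxyphenyl)ethenyl]-2,3-dihydro-1-benzofuran
Conditions: Pd2(dba)3 (3 mol%), [HP(t-Bu)3]BF4 (12 mol%), Cy2NMe, 1,4-dioxane, 110 °C
Reagents that add atoms: none
Why: Mizoroki–Heck coupling of an unhindered aryl chloride under bulky trialkylphosphine catalysis; syn insertion and syn β-hydride elimination give the E stilbene. Aryl methanesulfonates do not add to this catalyst.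

Step 18
Reactants: 31 stilbene bis(methanesulfonate)
Product: 32 4-[(2R,3R)-7-[(2R,3R)-3-(3,5-dimethoxyphenyl)-4-methoxy-6-[(E)-2-(4-methoxyphenyl)ethenyl]-2,3-dihydro-1-benzofuran-2-yl]-3-(3,5-dimethoxyphenyl)-4-methoxy-2,3-dihydro-1-benzofuran-2-yl]benzene-1,3-diol
Conditions: 2 M NaOH (aq.), MeOH/THF, 60 °C; then 1 M HCl
Reagents that add atoms: none
Why: Hydroxide cleaves the S–O bonds of the two aryl methanesulfonates; the methyl ethers, the alkene and the dihydrofurans (no acidifying ester left) are stable to base.

Step 19
Reactants: 32 heptamethyl ether bisphenol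
Product: 33 (2R,3R)-2-[(2R,3R)-2-(2,4-dihydroxyphenyl)-3-(3,5-dihydroxyphenyl)-4-hydroxy-2,3-dihydro-1-benzofuran-7-yl]-3-(3,5-dihydroxyphenyl)-6-[(E)-2-(4-hydroxyphenyl)ethenyl]-2,3-dihydro-1-benzofuran-4-ol
Conditions: BBr3 (15 equiv), CH2Cl2, −78 °C to rt; then MeOH, H2O
Reagents that add atoms: none
Why: Lewis-acid cleavage of the seven aryl methyl ethers (boron tribromide demethylation); the phenols are boron-bound until the quench, and any reversible opening of a benzylic ether bond should return to the more stable trans ring.

## Compound list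

1 | 4-bromobenzene-1,3-diol | Oc1ccc(Br)c(O)c1 | starting material
2 | 4-bromo-1,3-phenylene dimethanesulfonate | CS(=O)(=O)Oc1ccc(Br)c(OS(C)(=O)=O)c1 | intermediate
3 | [2,4-bis(methylsulfonyloxy)phenyl]boronic acid | CS(=O)(=O)Oc1ccc(B(O)O)c(OS(C)(=O)=O)c1 | intermediate
4 | 2-bromo-5-methoxyphenol | COc1ccc(Br)c(O)c1 | starting material
5 | 1-(3-bromo-2-hydroxy-6-methoxyphenyl)ethan-1-imine (boron-bound in the flask) | CC(=N)c1c(O)c(Br)ccc1OC | intermediate
6 | 1-(3-bromo-2-hydroxy-6-methoxyphenyl)ethan-1-one | CC(=O)c1c(O)c(Br)ccc1OC | intermediate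
7 | (E)-1-(3-bromo-2-hydroxy-6-methoxyphenyl)-3-(dimethylamino)prop-2-en-1-one | CN(C)/C=C/C(=O)c1c(O)c(Br)ccc1OC | intermediate
8 | 8-bromo-5-methoxy-4H-chromen-4-one | COc1ccc(Br)c2occc(=O)c12 | intermediate
9 | (2R)-8-bromo-2-[2,4-bis(methylsulfonyloxy)phenyl]-5-methoxy-2,3-dihydro-4H-chromen-4-one | Brc1ccc(OC)c2c1O[C@@H](c1ccc(OS(C)(=O)=O)cc1OS(C)(=O)=O)CC2=O | intermediate
10 | 8-bromo-2-[2,4-bis(methylsulfonyloxy)phenyl]-4,5-dimethoxy-2H-chromene, C2 as in 9 | Brc1ccc(OC)c2c1O[C@@H](c1ccc(OS(C)(=O)=O)cc1OS(C)(=O)=O)C=C2OC | intermediate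
11 | 3-[acetoxy(phenyl)-λ3-iodanyl]-8-bromo-2-[2,4-bis(methylsulfonyloxy)phenyl]-4,4,5-trimethoxychromane, C2 as in 9, iodane trans to the C2 aryl group | Brc1ccc(OC)c2c1O[C@@H](c1ccc(OS(C)(=O)=O)cc1OS(C)(=O)=O)[C@H](I(OC(C)=O)c1ccccc1)C2(OC)OC | intermediate
12 | methyl (2R,3R)-7-bromo-2-[2,4-bis(methylsulfonyloxy)phenyl]-4-methoxy-2,3-dihydro-1-benzofuran-3-carboxylate | Brc1ccc(OC)c2c1O[C@@H](c1ccc(OS(C)(=O)=O)cc1OS(C)(=O)=O)[C@@H]2C(=O)OC | intermediate
13 | [(2R,3R)-2-[2,4-bis(methylsulfonyloxy)phenyl]-4-methoxy-3-(methoxycarbonyl)-2,3-dihydro-1-benzofuran-7-yl]boronic acid | OB(O)c1ccc(OC)c2c1O[C@@H](c1ccc(OS(C)(=O)=O)cc1OS(C)(=O)=O)[C@@H]2C(=O)OC | intermediate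
14 | 1-chloro-3,5-dimethoxybenzene | COc1cc(Cl)cc(OC)c1 | starting material
15 | (4-chloro-2,6-dimethoxyphenyl)lithium | [Li]c1c(OC)cc(Cl)cc1OC | intermediate
16 | 1-(4-chloro-2,6-dimethoxyphenyl)ethan-1-one | CC(=O)c1c(OC)cc(Cl)cc1OC | intermediate
17 | 1-(4-chloro-2-hydroxy-6-methoxyphenyl)ethan-1-one | CC(=O)c1c(O)cc(Cl)cc1OC | intermediate
18 | (E)-1-(4-chloro-2-hydroxy-6-methoxyphenyl)-3-(dimethylamino)prop-2-en-1-one | CN(C)/C=C/C(=O)c1c(O)cc(Cl)cc1OC | intermediate
19 | 7-chloro-5-methoxy-4H-chromen-4-one | COc1cc(Cl)cc2occc(=O)c12 | intermediate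
20 | methyl (2R,3R)-2-[2,4-bis(methylsulfonyloxy)phenyl]-7-[(2R)-7-chloro-5-methoxy-4-oxo-3,4-dihydro-2H-chromen-2-yl]-4-methoxy-2,3-dihydro-1-benzofuran-3-carboxylate | Clc1cc(OC)c2c(c1)O[C@@H](c3ccc(OC)c4c3O[C@@H](c3ccc(OS(C)(=O)=O)cc3OS(C)(=O)=O)[C@@H]4C(=O)OC)CC2=O | intermediate
21 | 4-methyl enol ether of 20 (7-chloro-4,5-dimethoxy-2H-chromen-2-yl unit, all centres as in 20) | Clc1cc(OC)c2c(c1)O[C@@H](c3ccc(OC)c4c3O[C@@H](c3ccc(OS(C)(=O)=O)cc3OS(C)(=O)=O)[C@@H]4C(=O)OC)C=C2OC | intermediate
22 | 3-[acetoxy(phenyl)-λ3-iodanyl] 4,4-dimethyl ketal of 20, iodane trans to the C2 aryl group, other centres as in 20 | Clc1cc(OC)c2c(c1)O[C@@H](c3ccc(OC)c4c3O[C@@H](c3ccc(OS(C)(=O)=O)cc3OS(C)(=O)=O)[C@@H]4C(=O)OC)[C@H](I(OC(C)=O)c3ccccc3)C2(OC)OC | intermediate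
23 | methyl (2R,3R)-2-[(2R,3R)-2-[2,4-bis(methylsulfonyloxy)phenyl]-4-methoxy-3-(methoxycarbonyl)-2,3-dihydro-1-benzofuran-7-yl]-6-chloro-4-methoxy-2,3-dihydro-1-benzofuran-3-carboxylate | Clc1cc(OC)c2c(c1)O[C@@H](c3ccc(OC)c4c3O[C@@H](c3ccc(OS(C)(=O)=O)cc3OS(C)(=O)=O)[C@@H]4C(=O)OC)[C@@H]2C(=O)OC | intermediate
24 | (2R,3R)-2-[(2R,3R)-2-[2,4-bis(methylsulfonyloxy)phenyl]-3-carboxy-4-methoxy-2,3-dihydro-1-benzofuran-7-yl]-6-chloro-4-methoxy-2,3-dihydro-1-benzofuran-3-carboxylic acid | Clc1cc(OC)c2c(c1)O[C@@H](c3ccc(OC)c4c3O[C@@H](c3ccc(OS(C)(=O)=O)cc3OS(C)(=O)=O)[C@@H]4C(=O)O)[C@@H]2C(=O)O | intermediate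
25 | bis(1,3-dioxoisoindolin-2-yl) ester of 24 | Clc1cc(OC)c2c(c1)O[C@@H](c3ccc(OC)c4c3O[C@@H](c3ccc(OS(C)(=O)=O)cc3OS(C)(=O)=O)[C@@H]4C(=O)ON5C(=O)c6ccccc6C5=O)[C@@H]2C(=O)ON1C(=O)c3ccccc3C1=O | intermediate
26 | 1-bromo-3,5-dimethoxybenzene | COc1cc(Br)cc(OC)c1 | starting material
27 | (3,5-dimethoxyphenyl)magnesium bromide | COc1cc([Mg]Br)cc(OC)c1 | intermediate
28 | (3,5-dimethoxyphenyl)zinc chloride | COc1cc([Zn]Cl)cc(OC)c1 | intermediate
29 | (2R,3R)-2-[(2R,3R)-2-[2,4-bis(methylsulfonyloxy)phenyl]-3-(3,5-dimethoxyphenyl)-4-methoxy-2,3-dihydro-1-benzofuran-7-yl]-6-chloro-3-(3,5-dimethoxyphenyl)-4-methoxy-2,3-dihydro-1-benzofuran | Clc1cc(OC)c2c(c1)O[C@@H](c3ccc(OC)c4c3O[C@@H](c3ccc(OS(C)(=O)=O)cc3OS(C)(=O)=O)[C@@H]4c3cc(OC)cc(OC)c3)[C@@H]2c1cc(OC)cc(OC)c1 | intermediate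
30 | 4-methoxystyrene | C=Cc1ccc(OC)cc1 | starting material
31 | (2R,3R)-2-[(2R,3R)-2-[2,4-bis(methylsulfonyloxy)phenyl]-3-(3,5-dimethoxyphenyl)-4-methoxy-2,3-dihydro-1-benzofuran-7-yl]-3-(3,5-dimethoxyphenyl)-4-methoxy-6-[(E)-2-(4-methoxyphenyl)ethenyl]-2,3-dihydro-1-benzofuran | COc1ccc(/C=C/c2cc(OC)c3c(c2)O[C@@H](c2ccc(OC)c4c2O[C@@H](c2ccc(OS(C)(=O)=O)cc2OS(C)(=O)=O)[C@@H]4c2cc(OC)cc(OC)c2)[C@@H]3c2cc(OC)cc(OC)c2)cc1 | intermediate
32 | 4-[(2R,3R)-7-[(2R,3R)-3-(3,5-dimethoxyphenyl)-4-methoxy-6-[(E)-2-(4-methoxyphenyl)ethenyl]-2,3-dihydro-1-benzofuran-2-yl]-3-(3,5-dimethoxyphenyl)-4-methoxy-2,3-dihydro-1-benzofuran-2-yl]benzene-1,3-diol | COc1ccc(/C=C/c2cc(OC)c3c(c2)O[C@@H](c2ccc(OC)c4c2O[C@@H](c2ccc(O)cc2O)[C@@H]4c2cc(OC)cc(OC)c2)[C@@H]3c2cc(OC)cc(OC)c2)cc1 | intermediate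
33 | (2R,3R)-2-[(2R,3R)-2-(2,4-dihydroxyphenyl)-3-(3,5-dihydroxyphenyl)-4-hydroxy-2,3-dihydro-1-benzofuran-7-yl]-3-(3,5-dihydroxyphenyl)-6-[(E)-2-(4-hydroxyphenyl)ethenyl]-2,3-dihydro-1-benzofuran-4-ol (CNP0217875.2) | Oc1ccc(/C=C/c2cc(O)c3c(c2)O[C@@H](c2ccc(O)c4c2O[C@@H](c2ccc(O)cc2O)[C@@H]4c2cc(O)cc(O)c2)[C@@H]3c2cc(O)cc(O)c2)cc1 | target

## Step count and least certain steps

Total step count: 19. Longest linear sequence: 13 steps (4 through steps 3, 4, 5, 6, 7, 11, 12, 13, 14, 16, 17, 18, 19 to 33).

Step 6 (key step).
- What may go wrong: the iodane 11 could be diverted into a shift of the C2 aryl group or into loss of the C3 hydrogen (isoflavone or flavone formation), or acid could ionise the C2–O1 bond and erode enantiopurity. The sulfonates are there to prevent all three.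
- Fallback, from 9 back to 12:
  - Nitrosation at C3 with isoamyl nitrite and HCl should give the 3-hydroxyimino ketone F1.
  - Chloramine (Forster reaction) should turn it into the α-diazo ketone F2.
  - Irradiation in methanol should give a Wolff ring contraction. Only the acyl-bound arene carbon can migrate in it, so no aryl shift from C2 is possible.
  - The ester may form as the C3 epimer F3; a catalytic amount of DBU at low temperature should equilibrate it to 12.

Step 12.
- What may go wrong: ring C, which still has a para methoxy group and an ortho ether oxygen, could migrate from C2 to C3 in 22 in competition with the ring A carbon, whose para chlorine lowers its aptitude slightly.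
- Fallback, from 20 back to 23: the same three operations. Nitrosation gives the oxime F4, chloramine gives the diazo ketone F5, and Wolff contraction in methanol gives the ring B ester, with its C3 epimer F6 equilibrated to 23.

Step 11.
- What may go wrong: transfer of the ortho-substituted, electron-rich aryl group from boron to palladium may be slow, so that protodeboronation of 13 consumes the valuable partner; or the ligand may not override a substrate bias.
- Fallback, from 13 and 19 back to 20: a Hayashi–Miyaura addition with a chiral diene complex of monovalent rhodium generated from [RhCl(C2H4)2]2. The aryl group there passes to a rhodium hydroxide, which is less sensitive to ortho substitution. This makes no new compound (F0).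

Step 16.
- What may go wrong: after the first coupling the second may lag, and a benzylic radical may be reduced, or its nickel adduct may undergo β-hydride elimination to a benzofuran.
- Fallback, from 24 and 26 back to 29: photoredox/nickel dual catalytic decarboxylative arylation of the free diacid with the aryl bromide (Ir[dF(CF3)ppy]2(dtbbpy)PF6, NiCl2(glyme), 4,4'-di-tert-butyl-2,2'-bipyridine, Cs2CO3, DMF, blue light). No active ester and no organozinc are involved. This makes no new compound (F0).

Step 19.
- What may go wrong: the Lewis acid may ionise the benzylic C2–O1 or C2'–O1' bonds (ring opening, capture by a neighbouring arene) or HBr may add to the stilbene before all seven ethers are cleaved.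
- Fallback, from 32 back to 33: nucleophilic demethylation with sodium ethanethiolate in DMF at 140 °C under argon, in which the methyl groups are removed by substitution and no cation is formed. This makes no new compound (F0).

## Further compounds

F1 | step 6 | 3-hydroxyimino derivative of 9 (C2 as in 9) | Brc1ccc(OC)c2c1O[C@@H](c1ccc(OS(C)(=O)=O)cc1OS(C)(=O)=O)C(=NO)C2=O
F2 | step 6 | 3-diazo derivative of 9 (C2 as in 9) | Brc1ccc(OC)c2c1O[C@@H](c1ccc(OS(C)(=O)=O)cc1OS(C)(=O)=O)C(=[N+]=[N-])C2=O
F3 | step 6 | C3 epimer of 12 (cis ester) | Brc1ccc(OC)c2c1O[C@@H](c1ccc(OS(C)(=O)=O)cc1OS(C)(=O)=O)[C@H]2C(=O)OC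
F4 | step 12 | 3-hydroxyimino derivative of 20 at the chromanone (other centres as in 20) | Clc1cc(OC)c2c(c1)O[C@@H](c3ccc(OC)c4c3O[C@@H](c3ccc(OS(C)(=O)=O)cc3OS(C)(=O)=O)[C@@H]4C(=O)OC)C(=NO)C2=O
F5 | step 12 | 3-diazo derivative of 20 at the chromanone (other centres as in 20) | Clc1cc(OC)c2c(c1)O[C@@H](c3ccc(OC)c4c3O[C@@H](c3ccc(OS(C)(=O)=O)cc3OS(C)(=O)=O)[C@@H]4C(=O)OC)C(=[N+]=[N-])C2=O
F6 | step 12 | epimer of 23 at C3 of ring B (cis ester) | Clc1cc(OC)c2c(c1)O[C@@H](c3ccc(OC)c4c3O[C@@H](c3ccc(OS(C)(=O)=O)cc3OS(C)(=O)=O)[C@@H]4C(=O)OC)[C@H]2C(=O)OC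
F0 | step 11 | none | none
F0 | step 16 | none | none
F0 | step 19 | none | none
A1 | alternative 1 | (2R,3R)-6-bromo-2-[(2R,3R)-2-(2,4-dimethoxyphenyl)-3-(3,5-dimethoxyphenyl)-4-methoxy-2,3-dihydro-1-benzofuran-7-yl]-3-(3,5-dimethoxyphenyl)-4-methoxy-2,3-dihydro-1-benzofuran | Brc1cc(OC)c2c(c1)O[C@@H](c1ccc(OC)c3c1O[C@@H](c1ccc(OC)cc1OC)[C@@H]3c1cc(OC)cc(OC)c1)[C@@H]2c1cc(OC)cc(OC)c1
A2 | alternative 1 | 1,3-dioxoisoindolin-2-yl 3-[4-bromo-2-(tert-butyldimethylsilyloxy)-6-methoxyphenyl]-3-(3,5-dimethoxyphenyl)-2-[(2R,3R)-2-(2,4-dimethoxyphenyl)-3-(3,5-dimethoxyphenyl)-4-methoxy-2,3-dihydro-1-benzofuran-7-yl]propanoate (chain C3 configured as C3 of A1, either epimer at chain C2) | O=C(ON1C(=O)c2ccccc2C1=O)C(c1ccc(OC)c2c1O[C@@H](c1ccc(OC)cc1OC)[C@@H]2c1cc(OC)cc(OC)c1)[C@@H](c1c(OC)cc(Br)cc1O[Si](C)(C)C(C)(C)C)c1cc(OC)cc(OC)c1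
A3 | alternative 2 | nona-O-methyl ether of 33 | COc1ccc(/C=C/c2cc(OC)c3c(c2)O[C@@H](c2ccc(OC)c4c2O[C@@H](c2ccc(OC)cc2OC)[C@@H]4c2cc(OC)cc(OC)c2)[C@@H]3c2cc(OC)cc(OC)c2)cc1
A4 | alternative 2 | 4-methoxy-6-[(E)-2-(4-methoxyphenyl)ethenyl]-2H-pyran-2-one carrying at C3 the 1-(3,5-dimethoxyphenyl)-2-(ethynyloxy)-2-[(2R,3R)-2-(2,4-dimethoxyphenyl)-3-(3,5-dimethoxyphenyl)-4-methoxy-2,3-dihydro-1-benzofuran-7-yl]ethyl chain, chain centres configured as C3 and C2 of A3 | C#CO[C@@H](c1ccc(OC)c2c1O[C@@H](c1ccc(OC)cc1OC)[C@@H]2c1cc(OC)cc(OC)c1)[C@H](c1cc(OC)cc(OC)c1)C1=C(OC)C=C(/C=C/c2ccc(OC)cc2)OC1=O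
A5 | alternative 3 | methyl (2R,3R)-2-[(2R,3R)-2-(2,4-dimethoxyphenyl)-3-(3,5-dimethoxyphenyl)-4-methoxy-2,3-dihydro-1-benzofuran-7-yl]-3-(3,5-dimethoxyphenyl)-4-oxo-2,3,4,5,6,7-hexahydro-1-benzofuran-6-carboxylate (both C6 epimers) | COC(=O)C1CC(=O)C2=C(C1)O[C@@H](c1ccc(OC)c3c1O[C@@H](c1ccc(OC)cc1OC)[C@@H]3c1cc(OC)cc(OC)c1)[C@@H]2c1cc(OC)cc(OC)c1
A6 | alternative 3 | methyl 3,5-dioxocyclohexane-1-carboxylate | COC(=O)C1CC(=O)CC(=O)C1
A7 | alternative 3 | (2R,3R)-2-(2,4-dimethoxyphenyl)-3-(3,5-dimethoxyphenyl)-7-[(E)-2-(3,5-dimethoxyphenyl)ethenyl]-4-methoxy-2,3-dihydro-1-benzofuran | COc1cc(/C=C/c2ccc(OC)c3c2O[C@@H](c2ccc(OC)cc2OC)[C@@H]3c2cc(OC)cc(OC)c2)cc(OC)c1
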